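## Structural features

- The target has three rings. Ring A is a ten-membered carbocycle (C1–C10). Ring B is a 3(2H)-furanone made by an oxygen bridge from C10 to C3 (O–C3=C2–C1(=O)–C10). Ring C is an α-methylene-γ-butyrolactone fused at C6/C7 (C11–C13).
- Five contiguous stereocentres run from C6 to C10. On ring A the C6–O, C7–C11, C8–O and C9–O bonds all lie on one face, so the lactone is cis-fused and the C8/C9 diol is erythro. C10 carries its methyl on that same face and its bridge oxygen on the other.
- C8 bears a methacrylate and C9 a free hydroxyl, so two neighbouring secondary oxygens must be told apart.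
- Fragile groups are the exocyclic methylene lactone and the methacrylate (both Michael acceptors), the cross-conjugated vinylogous ester of ring B, and the lactone itself, which can migrate to O8 under base once O8 is free.
- The real difficulty is ring A: a strained medium ring holding a diene C2=C3–C4=C5 that is trans at C2=C3 (forced by ring B) and cis at C4=C5, next to a quaternary carbinol.
- That cis,trans-diene is what conrotatory opening of a cis-fused cyclobutene delivers. The key step therefore builds C2–C3 and C4–C5 by adding an alkyne C3≡C4, tethered through the C10 oxygen, across the C2=C5 alkene of an eight-membered enone; the temporary C2–C5 bond is then broken thermally.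

## Logic of the disconnections

1. **31 ⇒ 29 + 30.** The O8–acyl bond is cut last-formed because the methacrylate is the most labile group and a second Michael acceptor. This keeps it out of every earlier step. The forward step must discriminate O8 from O9.

2. **29 ⇒ 28 ⇒ 26 ⇒ 25.** The O8/O9 hydroxyls go back to an acetonide, and C11=C13 goes back to C11(H)–C13H2–O-benzyl-type ether (the C13–O bond is re-added). This gives a robust, non-electrophilic intermediate for light and heat. Forward, the base-mediated elimination must precede acetonide removal, so that no free O8 meets base.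

3. **25 ⇒ 24.** The C2–C5 σ bond is re-formed (retro-electrocyclic opening). The strained ten-membered ring becomes an eight-membered ring carrying a cis-fused cyclobutene. Forward, the conrotation can go one way only and the ring fusion must be cis.

4. **24 ⇒ 23.** C2–C3 and C4–C5 are cut (retro-[2+2]). Two rings and the C2/C5 stereocentres disappear, leaving a cyclooctenone and a propynyl ether on O10. Forward, the tether must set face and regiochemistry and the excited enone must be trapped quickly.

5. **23 ⇒ 22 ⇒ 21.** The C1 ketone and C12 lactone carbonyl are returned to a silylated carbinol and lactol. Forming the ynol ether needs KH and n-BuLi, which neither carbonyl would survive. Forward, the re-oxidation must be neutral and must spare the ynol ether.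

6. **21 ⇒ 17 + 18 (and MeI).** O10–C3 and C4–C15 are cut. The ynol ether is the most sensitive group, so it is made as late as possible, but after metathesis (an enyne pathway would otherwise compete). Forward, O10 must be the only free hydroxyl and neighbouring silyl groups must not migrate.

7. **17 ⇒ 16 ⇒ 15.** Silyl groups are removed and C1/C12 returned to ketone and lactone. This connects the base-stable form to the carbonyl form in which the ring is closed.

8. **15 ⇒ 14.** C2=C5 is cut (retro-metathesis), opening ring A's eight-membered precursor to a chain with a vinyl ketone and a propenyl group. Forward, an eight-membered ring must close; the two cis-fused five-membered rings and the quaternary C10 provide the pre-organisation.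

9. **14 ⇒ 11 + 12.** C1–C10 is cut. The quaternary carbinol comes from a methyl ketone and an acryloyl anion equivalent. Forward, the addition must take the chelated face set by O9 and must prefer the ketone to the lactone.

10. **11 ⇒ 10 ⇒ 9.** The C10 ketone goes back to a vinyl group, and the C13–O bond is removed (retro-oxa-Michael). This exposes the methylene lactone as the point where C13 oxygen is introduced. Forward, oxidation must choose the terminal alkene over the propenyl group.

11. **9 ⇒ 6 + 7.** C6–C7 and O6–C12 are cut. One allylation-lactonisation sets C6 and C7 together. Forward, it needs syn selectivity (cis-lactone) and attack on the correct face next to C8.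

12. **6 ⇒ 5 ⇒ 3 + 4.** C7–C11 is cut, with allylic transposition of the leaving group. The three lactone carbons come from an acrylate. The forward step needs only an aldehyde at C7.

13. **3 ⇒ 2 ⇒ 1.** The C10–O ring bond and C14–I are reconnected (retro-fragmentation). C8 and C9 come from the chiral pool with both chain ends already differentiated. Forward, the cis-aldehyde must not epimerise.

## Other disconnections considered

Alternative 1: The cut is at C8=C9, after removing the two hydroxyls. In the forward direction the second-generation Hoveyda–Grubbs catalyst would join a vinyl group on C7 with one on C10, lose ethylene, and close ring A as the Z-alkene A1; syn-dihydroxylation with OsO4 and C8 acylation would follow.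
- In its favour: rings B and C and the Z-C4=C5 alkene are made by ordinary acyclic chemistry; there is no photochemistry and no ynol ether; few protecting groups are needed. On step economy it is very probably the better plan.
- Against it here: metathesis must build a strained ten-membered ring that already holds the rigid ring B, between a vinyl group on a quaternary carbon and one beside the lactone, with the methylene lactone as a competing alkene and oligomerisation as the thermodynamic sink. The osmylation must then pick C8=C9 among four alkenes and the face cis to C7–C11, which only the ring conformation controls.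
- Comparison: the chosen plan takes C8/C9 from the chiral pool (certain configuration) and forms ring A in a strain-releasing step, whereas A1 is formed against strain. Both plans end with the same O8/O9 discrimination, so they are equal on that point.

Alternative 2: The cut is C3–C4, with C1–C6 reconnected (retro-oxy-Cope). Forward, KH with 18-crown-6 would turn a C1 carbinol bearing an ethoxyethynyl group into its alkoxide, and the [3,3] shift would expand a six-membered chiral-pool ring to the ten-membered 3-ethoxy-2,5-dienone A2.
- In its favour: the anionic oxy-Cope is one of the most dependable entries to ten-membered rings and carries no ring strain penalty in the transition state. The vinylogous ester needed for ring B appears directly. On reliability of the ring-forming step it is better than the photocycloaddition.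
- Against it here: A2 has its alkene at C5=C6 instead of C4=C5, an sp3 C4, no oxygen at C6, and C11 only at the isopropenyl oxidation level. Alkene transposition with C6 oxygenation, a three-stage oxidation to the lactone carbonyl and control of the Z geometry would all come after ring formation, on a sensitive medium ring.
- Comparison: the chosen plan has C6, C11, C12 and C13 at their final oxidation pattern before ring expansion and needs only deprotections afterwards; overall step count would probably be similar or longer for this alternative.

Alternative 3: The cuts are C7–C11 and C8–O. Forward, Bu3SnH with excess nitroxide would generate a vinyl radical at C11 from a bromoallyl acetal on O6; 5-exo cyclisation onto C7 and capture of the C8 radical would give the methylene lactol ether A3.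
- In its favour: ring C (as a lactol ether) and the C8–O bond form in one step, the methylene group needs no mask, and O8 (alkoxyamine) and O9 (silyl ether) are chemically distinct. On the O8/O9 problem it is clearly better than the chosen plan, which leaves this to a late selective acylation.
- Against it here: it does not address ring A, which would have to be made another way with a C7=C8 alkene in place. A vinyl radical in a medium ring has transannular options (C4=C5, C2=C3, 1,5-hydrogen shift), the nitroxide can intercept the vinyl radical before cyclisation, and the C8 configuration rests on the trapping face.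
- Comparison: it is complementary to the chosen ring construction rather than a rival. Its endgame (N–O cleavage, lactol oxidation, desilylation, acylation) is about equal in length to the chosen one.

Key step: step 15

Remarks on the chemistry (germacrane numbering throughout; C14 is the methyl on C10, C15 the methyl on C4):
- 2,3-O-Isopropylidene-D-erythronolactone carries the C8/C9 diol in the required absolute sense only if its carbonyl carbon becomes C7 and its CH2O carbon C10. Building C10 from the lactone carbonyl would give the antipodal diol. The D-ribose derivative 1 has the same diol with C7 already an acetal carbon and C10 already bonded to C14, so it is used instead.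
- The propynyl ether cannot be made on the keto lactone, because KH and n-BuLi are required. C1 and C12 are therefore carried as silylated carbinol and lactol through step 12 and re-oxidised. The C13 mask is a 4-methoxybenzyl ether, which survives the fluoride step where a silyl mask would not.
- Spectator centres are erased later: C7 in 5; C11 in 10–27 (C13 expected trans to C8); C1 and C12 in 16, 17 and 19–22 (epimer mixtures, left open in the SMILES).

## Route

Step 1
Reactants: 1 methyl 2,3-O-isopropylidene-β-D-ribofuranoside
Product: 2 methyl 5-deoxy-5-iodo-2,3-O-isopropylidene-β-D-ribofuranoside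
Conditions: I2, PPh3, imidazole, PhMe, 70 °C
Reagents that add atoms: iodine, II
Why: Garegg–Samuelsson iodination of the only free (primary) hydroxyl; the glycoside and acetonide are inert and no stereocentre is touched.

Step 2
Reactants: 2 methyl 5-deoxy-5-iodo-2,3-O-isopropylidene-β-D-ribofuranoside
Product: 3 (4R,5R)-2,2-dimethyl-5-vinyl-1,3-dioxolane-4-carbaldehyde (C7 aldehyde; C8/C9 acetonide; C10=C14 vinyl)
Conditions: Zn dust, THF/H2O 4:1, ultrasound, 40 °C; ether solution used at once
Reagents that add atoms: none
Why: Bernet–Vasella fragmentation: zinc inserts into C–I, the ring C–O bond is expelled and the hemiacetal anion collapses to the aldehyde with loss of methoxide; C8 and C9 are ribose C2 and C3 carried over unchanged, and immediate use avoids epimerisation of the cis-aldehyde at C8.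

Step 3
Reactants: 3 (4R,5R)-2,2-dimethyl-5-vinyl-1,3-dioxolane-4-carbaldehyde; 4 methyl acrylate
Product: 5 methyl 2-[hydroxy(2,2-dimethyl-5-vinyl-1,3-dioxolan-4-yl)methyl]acrylate (C7 epimers)
Conditions: DABCO (0.5 equiv), 1,4-dioxane/H2O 1:1, rt
Reagents that add atoms: none
Why: Morita–Baylis–Hillman reaction forms C7–C11; the α-alkoxy aldehyde is an activated acceptor and the aqueous medium shortens exposure of the epimerisable C8; the new C7 carbinol centre becomes sp2 in step 4.

Step 4
Reactants: 5 methyl 2-[hydroxy(2,2-dimethyl-5-vinyl-1,3-dioxolan-4-yl)methyl]acrylate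
Product: 6 methyl (Z)-2-(bromomethyl)-3-[(4S,5R)-2,2-dimethyl-5-vinyl-1,3-dioxolan-4-yl]acrylate
Conditions: NBS, Me2S, CH2Cl2, 0 °C to rt
Reagents that add atoms: N-bromosuccinimide, O=C1CCC(=O)N1Br
Why: The Corey–Kim reagent activates the hydroxyl as an alkoxysulfonium ion and bromide attacks the methylene terminus (SN2'); the trisubstituted alkene should form as the usual Z isomer with C8 cis to the CH2Br arm.

Step 5
Reactants: 6 methyl (Z)-2-(bromomethyl)-3-[(4S,5R)-2,2-dimethyl-5-vinyl-1,3-dioxolan-4-yl]acrylate; 7 (E)-but-2-enal
Product: 9 cis-α-methylene-γ-butyrolactone (C6 (E)-propenyl; C7 dioxolanyl), via syn-hydroxy ester 8 (not isolated)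
Conditions: In powder, THF/H2O 1:1, rt; then PPTS, CH2Cl2, rt
Reagents that add atoms: none
Why: Barbier-type allylation: the allylindium species adds through its γ-carbon C7 to the aldehyde (1,2) in a closed chair, and the geometry with C8 cis to C13 gives the syn C6/C7 pair and hence the cis-lactone on ring closure. With H8 eclipsing the alkene (allylic strain) the aldehyde should approach C7 anti to C9 and its cis-disposed C10 arm, which is the C7 configuration of the target. Indium tolerates water, the acetonide and the vinyl group.

Step 6
Reactants: 9 cis-α-methylene-γ-butyrolactone (C6 (E)-propenyl; C7 dioxolanyl)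
Product: 10 α-(4-methoxybenzyloxymethyl) lactone (C13 trans to C8)
Conditions: 4-MeOC6H4CH2OH (3 equiv), KOtBu (0.1 equiv), THF, 0 °C
Reagents that add atoms: 4-methoxybenzyl alcohol, COc1ccc(CO)cc1
Why: Base-catalysed oxa-Michael addition to the exocyclic acrylate masks the methylene lactone against metathesis, organometallics and the photochemistry; C11 is reprotonated under equilibrating conditions, and its configuration is immaterial because step 18 removes it.

Step 7
Reactants: 10 α-(4-methoxybenzyloxymethyl) lactone (C13 trans to C8)
Product: 11 C10 methyl ketone
Conditions: PdCl2 (10 mol %), CuCl (1 equiv), O2 (1 atm), DMF/H2O 7:1, rt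
Reagents that add atoms: water, O
Why: Wacker–Tsuji oxidation: the terminal vinyl group reacts much faster than the 1,2-disubstituted propenyl group, and hydroxypalladation at the internal carbon next to the acetonide gives the methyl ketone, whose methyl is C14 (ribose C5).

Step 8
Reactants: 11 C10 methyl ketone; 12 methoxyallene
Product: 14 α'-hydroxy vinyl ketone (C10 tertiary carbinol; C1 ketone), via methoxyallenyl carbinol 13 (not isolated)
Conditions: 11, MgBr2·OEt2, CH2Cl2/Et2O, −78 °C; 1-lithio-1-methoxyallene (from 12, n-BuLi, THF, −40 °C), −78 °C; then 1 M H2SO4, THF, 0 °C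
Reagents that add atoms: water, O
Why: The lithiated alkoxyallene is an acryloyl anion equivalent (1,2-addition, then enol ether hydrolysis); it should attack the magnesium chelate between the ketone oxygen and O9 from the face away from C8 (chelation control), which puts the C10 methyl cis to O9 as the target requires. At −78 °C the activated ketone should react well ahead of the lactone.

Step 9
Reactants: 14 α'-hydroxy vinyl ketone (C10 tertiary carbinol; C1 ketone)
Product: 15 α'-hydroxy cyclooctenone fused to lactone and acetonide
Conditions: second-generation Hoveyda–Grubbs catalyst RuCl2(H2IMes)(=CH-C6H4-2-OiPr) (10 mol %), PhMe (2 mM), 80 °C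
Reagents that add atoms: none
Why: Ring-closing metathesis forms C2=C5 with loss of propene (initiation at the propenyl group, closure on the vinyl ketone); the two cis-fused five-membered rings and the quaternary C10 hold the chain ends close, and an eight-membered ring allows only the Z alkene.

Step 10
Reactants: 15 α'-hydroxy cyclooctenone fused to lactone and acetonide
Product: 16 cyclooctene C1 carbinol C12 lactol (epimer mixture at C1 and C12)
Conditions: iBu2AlH (4 equiv), CH2Cl2, −78 °C; Rochelle salt
Reagents that add atoms: none
Why: iBu2AlH reduces the enone 1,2 and stops the lactone at the lactol at −78 °C; both carbonyls must be absent during the strongly basic step 12, and both new carbinol centres return to carbonyls in step 14.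

Step 11
Reactants: 16 cyclooctene C1 carbinol C12 lactol (epimer mixture at C1 and C12)
Product: 17 bis(triisopropylsilyl) ether with free C10 hydroxyl
Conditions: iPr3SiOTf (2.3 equiv), 2,6-lutidine, CH2Cl2, −78 to 0 °C
Reagents that add atoms: triisopropylsilyl trifluoromethanesulfonate, CC(C)[Si](C(C)C)(C(C)C)OS(=O)(=O)C(F)(F)F
Why: The silyl triflate silylates the secondary allylic and the anomeric hydroxyl but not the tertiary C10 hydroxyl; triisopropylsilyl is chosen because it resists O-to-O migration to a neighbouring alkoxide in step 12.

Step 12
Reactants: 17 bis(triisopropylsilyl) ether with free C10 hydroxyl; 18 trichloroethylene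
Product: 21 C10 1-propynyl ether, via dichlorovinyl ether 19 (not isolated), via lithium alkynyl ether 20 (not isolated)
Conditions: KH, THF, 0 °C; 18, 0 °C to rt; n-BuLi (3 equiv), −78 to −40 °C; MeI, HMPA, −78 to 0 °C; basic alumina
Reagents that add atoms: iodomethane, CI
Why: Ynol ether synthesis through the 1,2-dichlorovinyl ether: the potassium alkoxide adds to dichloroacetylene formed in situ from 18, n-BuLi effects β-elimination and chlorine–lithium exchange, and the lithium alkoxyacetylide is methylated at carbon (this methyl is C15). The substrate has no carbonyl group; the product is kept at or below room temperature because tertiary-alkyl ynol ethers lose ketene by a retro-ene path on heating.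

Step 13
Reactants: 21 C10 1-propynyl ether
Product: 22 propynyl ether with free C1 carbinol and C12 lactol
Conditions: Bu4NF, THF, 0 °C to rt
Reagents that add atoms: none
Why: Fluoride-mediated desilylation under basic, non-acidic conditions leaves the ynol ether, the acetonide and the 4-methoxybenzyl ether intact.

Step 14
Reactants: 22 propynyl ether with free C1 carbinol and C12 lactol
Product: 23 cyclooctenone propynyl ether with masked lactone
Conditions: (nPr)4N[RuO4] (10 mol %), N-methylmorpholine N-oxide, 4 Å MS, CH2Cl2, 0 °C to rt
Reagents that add atoms: none
Why: Ley–Griffith oxidation converts the allylic alcohol into the enone and the lactol into the lactone under neutral conditions that the acid-sensitive ynol ether should tolerate; O6 is locked in the lactol ring, so the second allylic position cannot be oxidised.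

Step 15
Reactants: 23 cyclooctenone propynyl ether with masked lactone
Product: 24 bridged tricyclic alkoxycyclobutene
Conditions: hν (350 nm, Pyrex), degassed PhMe (2 mM), 0 °C
Reagents that add atoms: none
Why: Proposed new method: the closest known reaction type is the intramolecular enone–alkyne [2+2] photocycloaddition of alkynes on all-carbon tethers, followed thermally by cyclobutene opening; an ynol ether tied through oxygen to the α'-carbon of a cyclooctenone has not been used in it. n→π* excitation and intersystem crossing give the enone triplet, whose C2 terminus should attack the oxygen-bearing alkyne carbon C3 (5-exo-dig, a 1,5-closure through C1–C10–O) and close the oxolan-3-one ring B. The resulting 1,4-diradical (alkyl at C5, vinyl at C4) should then collapse by C4–C5 bonding to close the cyclobutene. C2 is set by the tether, which reaches only the enone face carrying the C10–O bond, so C5 and C9 end cis on ring B. C5 is set by closure of the short-lived diradical on that same face, giving the cis ring fusion (H2 and H5 cis). The step needs the straight regiochemistry (C3 to C2, C4 to C5), which the three-atom tether secures, and capture of the triplet before it twists towards the trans-enone, which the cis-fused lactone and dioxolane on C6–C9 and the five-membered first closure should favour. Irradiation above 340 nm, stopped at full conversion, should limit a secondary 1,3-acyl shift of the β,γ-unsaturated ketone formed.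

Step 16
Reactants: 24 bridged tricyclic alkoxycyclobutene
Product: 25 ten-membered furanone Z,E-dienone with masked lactone and acetonide
Conditions: PhMe, BHT (trace), 90 °C
Reagents that add atoms: none
Why: Thermal conrotatory 4π electrocyclic opening breaks the temporary C2–C5 bond, as in the known opening of cis-bicyclo[n.2.0]alkenes to cis,trans-cycloalkadienes; ring B allows only outward rotation of C1 at C2, so C6 turns inward and C4=C5 should emerge Z. Relief of cyclobutene strain and formation of the vinylogous ester drive the ring expansion.

Step 17
Reactants: 25 ten-membered furanone Z,E-dienone with masked lactone and acetonide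
Product: 26 α-(hydroxymethyl) lactone
Conditions: DDQ, CH2Cl2/pH 7 buffer 10:1, 0 °C to rt
Reagents that add atoms: none
Why: Oxidative cleavage of the 4-methoxybenzyl ether (benzylic hydride abstraction, hydrolysis of the oxocarbenium ion); the buffered medium spares the acetonide and the electron-poor dienone should be inert to DDQ.

Step 18
Reactants: 26 α-(hydroxymethyl) lactone
Product: 28 α-methylene lactone acetonide, via mesylate 27 (not isolated)
Conditions: MsCl, Et3N, CH2Cl2, 0 °C; then DBU, 0 °C to rt
Reagents that add atoms: none
Why: Mesylation of the primary alcohol and E1cB elimination through the lactone enolate give the exocyclic methylene and remove the C11 centre; no hydroxyl is free, so the lactone cannot migrate.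

Step 19
Reactants: 28 α-methylene lactone acetonide
Product: 29 C8,C9-diol
Conditions: CF3CO2H/H2O 9:1, CH2Cl2, 0 °C
Reagents that add atoms: none
Why: Acid-catalysed acetal hydrolysis; the vinylogous ester and the methylene lactone tolerate cold aqueous acid, and acid rather than base is used so that the lactone does not shift to O8.

Step 20
Reactants: 29 C8,C9-diol; 30 methacrylic anhydride
Product: 31 target CNP0252578.5 (C8 methacrylate; C9 hydroxyl)
Conditions: 30 (1.1 equiv), Et3N, DMAP (5 mol %), CH2Cl2, −40 to 0 °C
Reagents that add atoms: none
Why: DMAP-catalysed acyl transfer; the C9 hydroxyl is neopentylic (next to quaternary C10) while the C8 hydroxyl lies between two CH carbons, so one equivalent of anhydride at low temperature should acylate O8, and any O9 ester can equilibrate to the less hindered O8 by 1,2-acyl shift.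

## Compound list

1 | methyl 2,3-O-isopropylidene-β-D-ribofuranoside | CO[C@@H]1O[C@H](CO)[C@H]2OC(C)(C)O[C@@H]12 | starting material
2 | methyl 5-deoxy-5-iodo-2,3-O-isopropylidene-β-D-ribofuranoside | CO[C@@H]1O[C@H](CI)[C@H]2OC(C)(C)O[C@@H]12 | intermediate
3 | (4R,5R)-2,2-dimethyl-5-vinyl-1,3-dioxolane-4-carbaldehyde | O=C[C@@H]1OC(C)(C)O[C@@H]1C=C | intermediate
4 | methyl acrylate | C=CC(=O)OC | starting material
5 | methyl 2-[hydroxy(2,2-dimethyl-5-vinyl-1,3-dioxolan-4-yl)methyl]acrylate, C7 epimers | C=C(C(=O)OC)C(O)[C@@H]1OC(C)(C)O[C@@H]1C=C | intermediate
6 | methyl (Z)-2-(bromomethyl)-3-[(4S,5R)-2,2-dimethyl-5-vinyl-1,3-dioxolan-4-yl]acrylate | COC(=O)/C(CBr)=C/[C@@H]1OC(C)(C)O[C@@H]1C=C | intermediate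
7 | (E)-but-2-enal | C/C=C/C=O | starting material
8 | syn-hydroxy ester (C6 carbinol, C7 dioxolanyl, methyl 2-methylene ester) | C=C(C(=O)OC)[C@@H]([C@@H](O)/C=C/C)[C@@H]1OC(C)(C)O[C@@H]1C=C | intermediate
9 | cis-α-methylene-γ-butyrolactone with C6 (E)-propenyl and C7 dioxolanyl | C=C1C(=O)O[C@@H](/C=C/C)[C@H]1[C@@H]2OC(C)(C)O[C@@H]2C=C | intermediate
10 | α-(4-methoxybenzyloxymethyl) lactone, C13 trans to C8 | COc1ccc(COC[C@@H]2C(=O)O[C@@H](/C=C/C)[C@H]2[C@@H]3OC(C)(C)O[C@@H]3C=C)cc1 | intermediate
11 | C10 methyl ketone | COc1ccc(COC[C@@H]2C(=O)O[C@@H](/C=C/C)[C@H]2[C@@H]3OC(C)(C)O[C@@H]3C(C)=O)cc1 | intermediate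
12 | methoxyallene (1-methoxypropa-1,2-diene) | COC=C=C | starting material
13 | methoxyallenyl carbinol | COc1ccc(COC[C@@H]2C(=O)O[C@@H](/C=C/C)[C@H]2[C@@H]3OC(C)(C)O[C@@H]3[C@@](C)(O)C(OC)=C=C)cc1 | intermediate
14 | α'-hydroxy vinyl ketone | COc1ccc(COC[C@@H]2C(=O)O[C@@H](/C=C/C)[C@H]2[C@@H]3OC(C)(C)O[C@@H]3[C@@](C)(O)C(=O)C=C)cc1 | intermediate
15 | α'-hydroxy cyclooctenone fused to lactone and acetonide | O[C@@]1(C)C(=O)/C=C\[C@@H]2OC(=O)[C@@H](COCc4ccc(OC)cc4)[C@@H]2[C@@H]3OC(C)(C)O[C@H]13 | intermediate
16 | cyclooctene C1 carbinol C12 lactol, epimers at C1 and C12 | O[C@@]1(C)C(O)/C=C\[C@@H]2OC(O)[C@@H](COCc4ccc(OC)cc4)[C@@H]2[C@@H]3OC(C)(C)O[C@H]13 | intermediate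
17 | bis(triisopropylsilyl) ether with free C10 hydroxyl | O[C@@]1(C)C(O[Si](C(C)C)(C(C)C)C(C)C)/C=C\[C@@H]2OC(O[Si](C(C)C)(C(C)C)C(C)C)[C@@H](COCc4ccc(OC)cc4)[C@@H]2[C@@H]3OC(C)(C)O[C@H]13 | intermediate
18 | trichloroethylene | ClC=C(Cl)Cl | starting material
19 | (E)-1,2-dichlorovinyl ether at O10 | Cl/C=C(Cl)\O[C@@]1(C)C(O[Si](C(C)C)(C(C)C)C(C)C)/C=C\[C@@H]2OC(O[Si](C(C)C)(C(C)C)C(C)C)[C@@H](COCc4ccc(OC)cc4)[C@@H]2[C@@H]3OC(C)(C)O[C@H]13 | intermediate
20 | lithium alkynyl ether at O10 | [Li]C#CO[C@@]1(C)C(O[Si](C(C)C)(C(C)C)C(C)C)/C=C\[C@@H]2OC(O[Si](C(C)C)(C(C)C)C(C)C)[C@@H](COCc4ccc(OC)cc4)[C@@H]2[C@@H]3OC(C)(C)O[C@H]13 | intermediate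
21 | C10 1-propynyl ether, bis-silylated | CC#CO[C@@]1(C)C(O[Si](C(C)C)(C(C)C)C(C)C)/C=C\[C@@H]2OC(O[Si](C(C)C)(C(C)C)C(C)C)[C@@H](COCc4ccc(OC)cc4)[C@@H]2[C@@H]3OC(C)(C)O[C@H]13 | intermediate
22 | propynyl ether with free C1 carbinol and C12 lactol | CC#CO[C@@]1(C)C(O)/C=C\[C@@H]2OC(O)[C@@H](COCc4ccc(OC)cc4)[C@@H]2[C@@H]3OC(C)(C)O[C@H]13 | intermediate
23 | cyclooctenone propynyl ether with masked lactone | CC#CO[C@@]1(C)C(=O)/C=C\[C@@H]2OC(=O)[C@@H](COCc4ccc(OC)cc4)[C@@H]2[C@@H]3OC(C)(C)O[C@H]13 | intermediate
24 | bridged tricyclic alkoxycyclobutene | C[C@]12OC3=C(C)[C@H]([C@H]3C1=O)[C@@H]4OC(=O)[C@@H](COCc6ccc(OC)cc6)[C@@H]4[C@@H]5OC(C)(C)O[C@H]25 | intermediate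
25 | ten-membered furanone Z,E-dienone with masked lactone and acetonide | C/C1=C/[C@@H]2OC(=O)[C@@H](COCc3ccc(OC)cc3)[C@@H]2[C@@H]4OC(C)(C)O[C@@H]4[C@@]5(C)OC1=CC5=O | intermediate
26 | α-(hydroxymethyl) lactone | C/C1=C/[C@@H]2OC(=O)[C@@H](CO)[C@@H]2[C@@H]4OC(C)(C)O[C@@H]4[C@@]5(C)OC1=CC5=O | intermediate
27 | C13 mesylate | C/C1=C/[C@@H]2OC(=O)[C@@H](COS(C)(=O)=O)[C@@H]2[C@@H]4OC(C)(C)O[C@@H]4[C@@]5(C)OC1=CC5=O | intermediate
28 | α-methylene lactone acetonide | C/C1=C/[C@@H]2OC(=O)C(=C)[C@@H]2[C@@H]4OC(C)(C)O[C@@H]4[C@@]5(C)OC1=CC5=O | intermediate
29 | C8,C9-diol | C/C1=C/[C@@H]2OC(=O)C(=C)[C@@H]2[C@H](O)[C@H](O)[C@@]3(C)OC1=CC3=O | intermediate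
30 | methacrylic anhydride | CC(=C)C(=O)OC(=O)C(C)=C | starting material
31 | CNP0252578.5 (C8 methacrylate, C9 hydroxyl) | C=C(C)C(=O)O[C@H]1[C@H]2C(=C)C(=O)O[C@H]2/C=C(/C)C2=CC(=O)[C@](C)(O2)[C@H]1O | target

## Step count and least certain steps

Total: 20 steps. Longest linear sequence: 20 steps (1 to 31); all other starting materials enter as single reagents.

**Step 15 (key step).** The most likely failure is relaxation of the cyclooctenone triplet by twisting towards the trans-enone, followed by dimerisation or addition, before the alkyne traps it. Charge transfer from the electron-rich ynol ether could also divert the diradical to the crossed regiochemistry, and over-irradiation could trigger a 1,3-acyl shift. The fallback uses known reaction types only and sets out from 11. Chelation-controlled addition of 1-ethoxyvinyllithium (ethyl vinyl ether, t-BuLi; ketone pre-complexed with MgBr2·OEt2 as in step 8) and dilute acid would give the α-hydroxy methyl ketone F1. Soft enolisation (MgBr2·OEt2, iPr2NEt) and C-acylation with 1-methacryloylbenzotriazole would give the α'-hydroxy 1,3-diketone F2. p-TsOH would cyclodehydrate this to the 5-isopropenyl-3(2H)-furanone F3, the classical furanone closure. Ring-closing metathesis of the isopropenyl group of F3 with the C6 propenyl group (second-generation Hoveyda–Grubbs catalyst, high dilution) would form C4=C5 and return to the route at 25, by-passing steps 8 to 16.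

**Step 8.** The likely failures are weak chelation control at C10 (the dioxolane oxygen is a modest ligand, so the open transition state may compete and give the C10 epimer) and competing enolisation of, or addition to, the lactone.

**Step 5.** The likely failure is poor facial selectivity at C7, or erosion of syn selectivity, through a loose transition state and E/Z equilibration of the allylindium species in water. The fallback sets out from 6 and uses a configurationally stable reagent in a closed transition state. Borylation (B2pin2, CuCl, KOAc, DMF) would give the allylboronate F4 with the geometry retained. Thermal allylboration of 7 (PhMe, 80 °C) followed by PPTS would give the hydroxy ester 8 and then 9, where it rejoins the route.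

**Step 9.** The likely failure is oligomerisation by cross-metathesis, because the electron-poor vinyl ketone closes slowly on the hindered alkylidene. The fallback sets out from 14 and moves ring closure to the sp3, silylated stage. iBu2AlH would give the acyclic carbinol lactol F5, and iPr3SiOTf/2,6-lutidine the bis-silyl ether F6. Metathesis of F6, with an allylic silyl ether in place of the enone, would return to the route at 17.

**Step 12.** The likely failures are sluggish addition of the hindered tertiary alkoxide, silyl migration from O1 to the potassium alkoxide (which would place the alkyne on the wrong oxygen), and retro-ene loss of ketene during work-up. The fallback sets out from 17 and avoids the potassium alkoxide. Formylation (acetic formic anhydride, pyridine, DMAP) would give the C10 formate F7. Dibromo-olefination (CBr4, PPh3) would give the 2,2-dibromovinyl ether F8. n-BuLi (Fritsch–Buttenberg–Wiechell rearrangement and deprotonation) would convert F8 into the lithium alkynyl ether 20, where it rejoins the route before methylation.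

**Step 20.** The likely failures are insufficient discrimination between O8 and O9, and base-induced migration of the lactone to the free O8. The fallback sets out from 29 and uses tin activation without amine base. Bu2SnO (MeOH, 65 °C) would give the dibutylstannylene acetal F9, and methacryloyl chloride (CH2Cl2, −20 °C) should acylate the less hindered tin-bound oxygen O8 and return to the route at 31.

## Further compounds

F1 | step 15 | α-hydroxy methyl ketone (C10 carbinol, C1 acetyl) | COc1ccc(COC[C@@H]2C(=O)O[C@@H](/C=C/C)[C@H]2[C@@H]3OC(C)(C)O[C@@H]3[C@@](C)(O)C(C)=O)cc1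
F2 | step 15 | α'-hydroxy 1,3-diketone with terminal isopropenyl | COc1ccc(COC[C@@H]2C(=O)O[C@@H](/C=C/C)[C@H]2[C@@H]3OC(C)(C)O[C@@H]3[C@@](C)(O)C(=O)CC(=O)C(C)=C)cc1
F3 | step 15 | 5-isopropenyl-3(2H)-furanone (ring B closed, ring A open at C4/C5) | COc1ccc(COC[C@@H]2C(=O)O[C@@H](/C=C/C)[C@H]2[C@@H]3OC(C)(C)O[C@@H]3[C@@]4(C)OC(C(C)=C)=CC4=O)cc1
F4 | step 5 | allylboronate (pinacolboryl in place of bromine in 6) | COC(=O)/C(CB1OC(C)(C)C(C)(C)O1)=C/[C@@H]2OC(C)(C)O[C@@H]2C=C
F5 | step 9 | acyclic C1 carbinol C12 lactol, epimers at C1 and C12 | COc1ccc(COC[C@@H]2C(O)O[C@@H](/C=C/C)[C@H]2[C@@H]3OC(C)(C)O[C@@H]3[C@@](C)(O)C(O)C=C)cc1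
F6 | step 9 | acyclic bis(triisopropylsilyl) ether | COc1ccc(COC[C@@H]2C(O[Si](C(C)C)(C(C)C)C(C)C)O[C@@H](/C=C/C)[C@H]2[C@@H]3OC(C)(C)O[C@@H]3[C@@](C)(O)C(O[Si](C(C)C)(C(C)C)C(C)C)C=C)cc1
F7 | step 12 | C10 formate of 17 | O=CO[C@@]1(C)C(O[Si](C(C)C)(C(C)C)C(C)C)/C=C\[C@@H]2OC(O[Si](C(C)C)(C(C)C)C(C)C)[C@@H](COCc4ccc(OC)cc4)[C@@H]2[C@@H]3OC(C)(C)O[C@H]13
F8 | step 12 | 2,2-dibromovinyl ether at O10 | BrC(Br)=CO[C@@]1(C)C(O[Si](C(C)C)(C(C)C)C(C)C)/C=C\[C@@H]2OC(O[Si](C(C)C)(C(C)C)C(C)C)[C@@H](COCc4ccc(OC)cc4)[C@@H]2[C@@H]3OC(C)(C)O[C@H]13
F9 | step 20 | O8,O9-dibutylstannylene acetal of 29 | C/C1=C/[C@@H]2OC(=O)C(=C)[C@@H]2[C@@H]4O[Sn](CCCC)(CCCC)O[C@@H]4[C@@]3(C)OC1=CC3=O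
A1 | alternative 1 | ten-membered Z-C8=C9 triene core | C/C1=C/[C@@H]2OC(=O)C(=C)[C@@H]2/C=C\[C@@]2(C)OC1=CC2=O
A2 | alternative 2 | ten-membered 3-ethoxy-2,5-dienone | O=C1/C=C(OCC)/[C@@H](C)/C=C/[C@H](C(C)=C)[C@@H]2OC(C)(C)O[C@@H]2[C@@]1(C)OCOC
A3 | alternative 3 | cis-fused methylene lactol ether with C8 alkoxyamine | CC[Si](CC)(CC)O[C@H]1[C@@H](ON2C(C)(C)CCCC2(C)C)[C@H]3C(=C)[C@@H](OCC)O[C@H]3/C=C(/C)C2=CC(=O)[C@]1(C)O2
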